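Readings and results stem from a simulated flask for substances that don't exist; the scatter is artificial.

Early on E outruns J: in the oak run at 8.00 min, E stands at 34.0% and J at 18.3%. The question is what that start is worth when D or Z goes in slowly.

| flask | D | Z | G | remark | time |
|---|---|---|---|---|---|
| oak | 0.30 M | 1.1 equiv | 1.5 equiv | run made earlier |  |
| alder | 0.20 M | 1.1 equiv | 1.5 equiv | run made earlier |  |
| maple | 0.45 M | 1.1 equiv | 1.5 equiv | run made earlier |  |
| east | 0.30 M | 1.10 equiv | 1.50 equiv | everything together at the start | 50 min |
| north-east | 0.30 M (in portions, 5, over 30 min) | 1.10 equiv | 1.50 equiv | first portion at the start, last at 30 min | 50 min |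
| north-west | 0.30 M | 1.10 equiv (fed, over 30 min) | 1.50 equiv | all else is in the flask from the start; the feed brings no volume worth counting | 50 min |
| west | 0.30 M (fed, over 30 min) | 1.10 equiv | 1.50 equiv | all else is in the flask from the start; the feed brings no volume worth counting | 50 min |

| run | time / min | E / % | J / % |
|---|---|---|---|
| oak | 8.00 | 34.0 | 18.3 |
| oak | 15.0 | 45.3 | 28.6 |
| oak | 25.0 | 49.9 | 39.1 |
| oak | 30.0 | 51.0 | 40.8 |
| oak | 40.0 | 53.0 | 44.1 |
| oak | 50.0 | 54.3 | 42.2 |
| alder | 2.00 | 13.5 | 2.9 |
| alder | 6.00 | 25.0 | 17.4 |
| alder | 10.0 | 31.9 | 26.7 |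
| alder | 15.0 | 36.1 | 35.3 |
| alder | 25.0 | 42.4 | 45.8 |
| alder | 30.0 | 44.2 | 49.4 |
| maple | 5.00 | 28.3 | 8.1 |
| maple | 10.0 | 41.6 | 16.7 |
| maple | 15.0 | 49.4 | 22.1 |
| maple | 20.0 | 57.0 | 29.3 |
| maple | 25.0 | 56.5 | 32.2 |
| maple | 30.0 | 59.7 | 32.4 |

(scatter of a reading: 1 percentage point)

- at the start none of G is in solution
- a reading or a percentage of J counts all its forms, free or not

- the flask that comes out highest in amount of E, in percent of the D charged, or "all alike" when all lie within 1.5 percentage points (east / north-east / north-west / west / all alike)
- E at the end, in percent of the D charged, east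
- E at the end, in percent of the D charged, north-east
- E at the end, in percent of the D charged, north-west
- E at the end, in percent of the D charged, west

Take the main step first. E and J together track the loss of D, and their sum in oak at 8.00 min gives a first-order constant of 0.0925 min⁻¹, a time constant of 10.8 min. Alder, at 0.20 M, reads 0.0919 min⁻¹ at 6.00 min, close to oak's value.

Now add the competition. What leaves D is taken to be an intermediate, caught by Z to give E and by dissolved G to give J. From 15.0 min to 50.0 min, oak gains 9 percentage points of E and 14 points of J, while c(Z) stands near 0.177 M. That ratio per molar of Z, with dissolved G taken as steady, is the selectivity factor, 3.74 M⁻¹, a reading from oak with the scatter of its readings. The zero of the scale is the even split, where the product of the factor and c(Z) equals one, at c(Z) of 0.267 M. With r for that product, the share going to E is r/(1+r).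

Z is spent as E forms, so c(Z) is taken midway through that spending. Last comes the dissolving of G, none of it in solution at the start: oak's early E to J ratio is 1.86, while the factor gives 0.852. West, I reckon, forgoes that early excess of E: at c(Z) of 0.249 M, with oak's last E standing for the spending, the share is 48.2%, and 5.31% of D stays unreacted at 50 min, which gives E of 45.6%.

The forecast names east highest, with 54.5% there, 50.5% for north-east, 26% for north-west and 50% for west, and says: “Feeding Z starves the E path”. Its factor is 4.5 per molar, and my west lies lower than its 46.5% low end.

The simulation gives 54.6% for east, 46.9% for north-east, 26.5% for north-west and 46.7% for west, so east leads by 7.7 points, against a margin of 1.5 points.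

    D → X (k = 0.00150 s⁻¹)
    Q + X → J (k = 19.0 M⁻¹ s⁻¹)
    Z + X → E (k = 7.20 M⁻¹ s⁻¹)
    G ⇌ Q, rate k4*(cs4 - [Q]) while solid is left; crystals form when [Q] > cs4 (solubility = 0.110 M, k = 0.00570 s⁻¹)
    L ⇌ J, rate k5*(cs5 - [J]) while solid is left; crystals form when [J] > cs5 (solubility = 31.0 mM, k = 0.120 s⁻¹)

West's 46.7% stands 1.1 points above the reckoning and 3.3 points below the forecast, with D at 5.71% after 50.0 min. A neighbour of east holds 2.80 equiv of Z. The same reckoning, again with oak's last E standing for the spending, puts its c(Z) at 0.759 M and r at 2.84, past the even split, so the reckoned share to E is 73.9%. That flask gives E of 76.3%.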